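## Structural features

The target is a fully substituted cyclohexane, numbered here C1 (OAc), C2 (OH), C3 (OH), C4 (oxirane CH), C5 (oxirane carbon) and C6 (OAc), with an oxirane fused across C4–C5 and an exocyclic C7H2 benzoate on C5. All six ring carbons are contiguous stereocentres. With the oxirane oxygen drawn up, O6 is up, O1 down, O2 up, O3 down and C7 down, so O6/O1/O2/O3 are all-trans (all equatorial in a chair), and the oxirane is cis to O6 and trans to O3. The fragile groups are the oxirane (acid, and base through Payne-type migration towards the C3 hydroxyl), the acetates next to free hydroxyls (acyl shift under base) and the primary benzoate. The real difficulty is not the ring itself but telling the acetylated C1/C6 diol from the free C2/C3 diol, four equatorial secondary hydroxyls of one kind, while the quaternary C5 is built with control. The key step exploits two facts: C7–C5–C6 is a dihydroxyacetone unit, and O6/O1 form a threo diol. The ring is therefore a seven-carbon ketose (C7, C5, C6, C1, C2, C3, C4) folded so that C4 bonds to the ketone carbon C5, and a nitro group on C4 supplies the carbanion for that bond. C2 and C3 carry the configuration of L-tartaric acid, and keeping their diol under one acetonide from the first compound onwards removes the differentiation problem. Re-derivation of the descriptors shows the bookkeeping to be self-consistent, so no structure needs correcting: (R,R) at C2/C3 of the target corresponds to (2R,3S) in the nitro aldehyde and to (R,R) in L-tartrate, and the L-threo sense of the rhamnulose-type aldolase (3R,4S in the unprotected ketose) gives O6 up and O1 down.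

## Logic of the disconnections

**18 ⇒ 17 (acetal C–O bonds on O2 and O3).** The last retrosynthetic operation re-bridges O2 and O3 with an isopropylidene group. A free C2/C3 diol in the aldehyde partner would leave four like hydroxyls after ring closure. A bridge that is already present in 1 costs no step and marks exactly the two hydroxyls that stay free in 18. The gain is that later acylations only have to distinguish primary, secondary and tertiary hydroxyls. The demand is a final hydrolysis mild enough for an oxirane, two acetates and a benzoate, and free of base.

**17 ⇒ 16 (C4–O bond of the oxirane).** Cutting the oxirane at C4 gives the trans-diaxial C4/C5 diol 16, with O5 as nucleophile and C4 as electrophile. O5 is tertiary and already on the upper face, so inversion at C4 places the oxirane cis to O6. The strained ring is traded for two hydroxyls. The forward step must activate only the secondary C4 hydroxyl and must do so without base, because acetates flank the free tertiary hydroxyl.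

**16 ⇒ 15 ⇒ 12 (C4–H, then C4=O back to C4–NO2).** The axial carbinol is traced to ketone 15 and this to nitro compound 12. The nitro group is what lets C4 act as a carbon nucleophile in the ring closure, and afterwards it must be exchanged for an oxygen of opposite configuration. The gain is that the C4 configuration is irrelevant up to 15. The demands are a Nef reaction that tolerates esters and a β-hydroxyl, and hydride delivery to the upper face of 15, directed by the free C5 hydroxyl.

**12 ⇒ 11 ⇒ 9 + 10 (three acyl C–O bonds).** Removing the two acetyl groups and then the benzoyl group leads to 9 and 10. In 9 the free hydroxyls differ in kind (one primary at C7, two secondary at C1 and C6, one tertiary at C5), so the order of acylation does the differentiation. No protecting group beyond the acetonide is needed. The demand is kinetic selectivity for the primary hydroxyl in the benzoylation, and the tertiary hydroxyl must stay free.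

**9 ⇒ 8 (O–P bond).** The phosphate on O7 that the enzyme requires is put back. The forward hydrolysis must run at a pH where retro-nitroaldol opening and acetal cleavage are both slow.

**8 ⇒ 7 ⇒ 5 + 6 (C4–C5, then C6–C1).** The ring is opened at C4–C5 by a retro-nitroaldol step to 7, and 7 is cut at C6–C1 by a retro-aldol step into 6 and 5. C7–C5–C6 is the three-carbon ketol of 6, O6/O1 are threo as a rhamnulose-type aldolase delivers them, and the all-equatorial array makes ring closure downhill. A carbocycle with six stereocentres thus falls apart into a commercial C3 unit and a four-carbon aldehyde with two stereocentres. The demands are that the enzyme accepts 5 and controls C6 and C1, and that ring closure is reversible so that C4 and C5 settle with the nitro group and the carbon substituent equatorial.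

**5 ⇒ 4 ⇒ 3 ⇒ 2 ⇒ 1 (aldehyde oxidation level; C–N, C–I and O–S bonds).** 5 is traced through 4, 3 and 2 to the C2-symmetric diol 1. In 1 both hydroxymethyl groups are equivalent, so one can become the aldehyde carbon and the other the nitromethyl carbon without any regiochemical question, and C2/C3 are already correct and protected. That leaves four functional-group steps from a bulk chiral-pool compound. The demands are mono-functionalisation of a symmetric diol, N- rather than O-alkylation of nitrite, and a base-free oxidation, since 5 has an acidic nitromethyl group and an epimerisable α-carbon.

## Other disconnections considered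

**Alternative 1:** The cut is the C4–C5 bond of a carbocycle in which C6 is a ketone and C5 still a methylene; it leads back to the 6-deoxyhex-5-enopyranoside A2. In the forward sense Hg(OCOCF3)2 (divalent mercury) in aqueous acetone adds water and mercury across the enol ether of A2, the hemiacetal collapses to a keto aldehyde, and the mercurated carbon closes onto the aldehyde to give the β-hydroxy cyclohexanone A1 (Ferrier carbocyclisation).
- In its favour: the reaction is of proven reliability on gluco-configured substrates. C1, C2 and C3 arrive from the sugar all-trans and already differentiated (4-methoxybenzyl on O1, benzyl on O2/O3). The new C4 hydroxyl is expected on the lower face, where a leaving group must sit.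
- Against it here: A1 lacks C7 and the C5 oxygen, so the quaternary centre, the C6 configuration and the oxirane must all be made afterwards (elimination across C4–C5, hydroxymethylation at C5, carbonyl reduction, face-selective epoxidation). This erases the C4 centre that the key step created. Benzyl-type ethers must be removed late beside an oxirane and esters, and a mercury salt is used.
- Comparison, structure: the chosen plan delivers C7, O5 and five ring stereocentres in final form at ring closure; this one delivers a ring with three sugar-derived centres.
- Comparison, mechanism: both close the same C4–C5 bond by addition of a stabilised carbanion to a carbonyl group. The Ferrier process is the equal of the chosen cascade in predictability and the better in documented scope and in hydroxyl differentiation.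
- Comparison, step economy: it is the poorer, with about six steps of sugar manipulation before and nine or more after the closure.

**Alternative 2:** The cut is the C6–O bond, formed as one bond of a 1,3-dioxolane spanning O5 and O6; it leads back to the achiral para-quinol A4 and isobutyraldehyde A5. In the forward sense a chiral BINOL-derived phosphoric acid lets the tertiary hydroxyl of A4 form a hemiacetal with A5, and the hemiacetal hydroxyl adds in an oxa-Michael fashion to one of the two enantiotopic enone carbons to give the cis-fused dioxolane enone A3.
- In its favour: A4 should be reachable in two steps from a commercial phenol, the C7 benzoate is present from the outset, and C5 and C6 are set together, cis, by catalysis. Up to the key step this route is clearly better than the chosen one in brevity, and it is the better in operational simplicity (no enzyme, no phosphate handling).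
- Against it here: A3 holds only two of the six stereocentres. C1 is a methylene, C2 a ketone and C3=C4 an alkene, so O1, O2, O3 and the C4 end of the oxirane must still be introduced all-trans by substrate control. This includes an α-oxygenation at C1 and a leaving group of defined configuration at C4 for closure by O5 after acid removal of the acetal. The enantioselection depends on the catalyst–aldehyde pair.
- Comparison, structure: the chosen plan has every oxygen and five final stereocentres in place after ring closure.
- Comparison, mechanism: catalyst-controlled desymmetrisation stands against enzyme control plus thermodynamic closure; both are catalytic and asymmetric, and the two are equal in elegance.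
- Comparison, step economy: shorter before the key step, but the oxygenation sequence after it is longer and stereochemically less secure than the seven-step endgame of the chosen plan.

**Alternative 3:** The cut is the C5–C6 bond between the two cis oxygens, which opens the ring to the keto aldehyde A7, a seven-carbon chain assembled from a six-carbon sugar lactone and a benzyloxymethyl unit. In the forward sense SmI2 (divalent samarium) reduces the aldehyde of A7 to a ketyl, which adds to the C5 ketone through a samarium-bridged transition state to give the cis-5,6-diol A6.
- In its favour: C5 and C6 are formed at ring closure with the cis relation the target needs, and C1–C4 come from the chiral pool. Every ring carbon already carries oxygen at the right oxidation level with O4 on the lower face, so no nitro-to-carbonyl exchange and no reduction are needed; on this point the alternative is better than the chosen plan. O1, O2 and O3/O4 also carry different protecting groups.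
- Against it here: A7 needs a long linear sequence (about ten steps). The face on which the diol forms rests only on the preference of the ketyl to add anti to a neighbouring alkoxy group. After acetonide removal O3 and O4 must be told apart for sulfonylation. O2 and O7 carry the same benzyl group although one ends as a hydroxyl and the other as a benzoate. The reagent needs strict exclusion of air.
- Comparison, structure: both closures create the C5 carbinol cis to O6, and the chosen step in addition makes C6–C1.
- Comparison, mechanism: kinetic, chelate-controlled radical addition stands against two reversible polar additions under enzyme and thermodynamic control. The pinacol closure is the equal of the chosen step in fixing C5 and C6 at the moment of closure.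
- Comparison, step economy: the chosen plan reaches its cyclitol in five steps, the alternative in about eleven, with endgames of similar length.

Key step: step 5

Assumption: 1 (the acetonide diol made on scale from L-tartaric acid), the lithium salt of 6, recombinant L-rhamnulose-1-phosphate aldolase and acid phosphatase are treated as purchasable, so no steps are counted for them.

## Steps

Step 1
Reactants: 1 2,3-O-isopropylidene-L-threitol
Product: 2 mono-4-toluenesulfonate of 1
Conditions: TsCl (1.05 equiv), Ag2O (1.5 equiv), KI (0.2 equiv), CH2Cl2, 0 °C to rt
Reagents that add atoms: 4-toluenesulfonyl chloride, Cc1ccc(cc1)S(Cl)(=O)=O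
Why: Ag2O-mediated monosulfonylation of a symmetric diol: the two hydroxymethyl groups are equivalent by C2 symmetry, and after the first sulfonylation the remaining hydroxyl loses the internal hydrogen bond that activated the first, so the second reaction is slower; no stereocentre is involved.

Step 2
Reactants: 2 mono-4-toluenesulfonate
Product: 3 iodo alcohol, [(4S,5R)-5-(iodomethyl)-2,2-dimethyl-1,3-dioxolan-4-yl]methanol
Conditions: NaI (3 equiv), butan-2-one, reflux
Reagents that add atoms: sodium iodide, [Na+].[I-]
Why: Finkelstein exchange, an SN2 displacement of the primary sulfonate by iodide driven by precipitation of the sodium sulfonate; the free hydroxyl does not cyclise because a trans-fused bicyclic ether would result.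

Step 3
Reactants: 3 iodo alcohol
Product: 4 nitro alcohol, [(4S,5S)-2,2-dimethyl-5-(nitromethyl)-1,3-dioxolan-4-yl]methanol
Conditions: NaNO2 (2 equiv), phloroglucinol (1 equiv), DMSO, 20 °C, dark
Reagents that add atoms: sodium nitrite, [Na+].[O-]N=O
Why: Kornblum substitution: the ambident nitrite ion is alkylated on nitrogen by the primary iodide in a dipolar aprotic solvent, and phloroglucinol traps the minor alkyl nitrite so that it cannot nitrosate the product; the neutral medium leaves acetal and stereocentres untouched.

Step 4
Reactants: 4 nitro alcohol
Product: 5 nitro aldehyde acetonide, (4R,5S)-2,2-dimethyl-5-(nitromethyl)-1,3-dioxolane-4-carbaldehyde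
Conditions: TEMPO (2,2,6,6-tetramethylpiperidin-1-oxyl, 10 mol %), PhI(OAc)2 (1.1 equiv), CH2Cl2, rt; used without storage
Reagents that add atoms: none
Why: Oxoammonium-mediated alcohol oxidation stops at the aldehyde in anhydrous CH2Cl2 and needs no base, which matters because 5 has an acidic nitromethyl group β to an acetal oxygen and an epimerisable α-carbon; the trans-dioxolane is in any case the more stable epimer.

Step 5
Reactants: 5 nitro aldehyde acetonide; 6 dihydroxyacetone phosphate
Product: 8 nitrocyclitol phosphate 2,3-acetonide, via open-chain aldol adduct 7 (not isolated)
Conditions: L-rhamnulose-1-phosphate aldolase (recombinant, from Escherichia coli), 5 (1.3 equiv), H2O/DMF 9:1, pH 7.0, 25 °C; then pH 7.5, 25 °C until 7 is consumed; anion-exchange isolation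
Reagents that add atoms: none
Why: In the active site the zinc-bound enediolate of 6 adds through its one exposed face to the aldehyde carbon of 5 and forms the C6–C1 bond of the open-chain L-threo adduct 7. At pH 7 the nitromethyl group of 7 is in equilibrium with its nitronate, whose carbon C4 adds to the C5 ketone in a reversible intramolecular Henry reaction and forms the C4–C5 bond. The closest known reaction type is the aldolase-catalysed addition of dihydroxyacetone phosphate to nitro aldehydes followed by spontaneous nitroaldol cyclisation to nitrocyclitols. The one ring is closed in the 6-exo-trig mode (nitronate carbon onto an exocyclic carbonyl), trans-fused to the dioxolane. C6 is controlled by the enzyme alone; C1 is controlled by the enzyme's presentation of the aldehyde face and is backed by thermodynamics, since only this epimer lets O6, O1, O2 and O3 all be equatorial and both additions are reversible; C4 and C5 are controlled by equilibration in the chair, which puts NO2 and CH2OPO3H2 equatorial and leaves the C5 hydroxyl axial and cis to O6. The selectivity the step needs is therefore diastereofacial at the aldehyde and at the ketone, the first secured by the enzyme and by the all-trans pattern inherited from 1, the second by the larger steric demand of the carbon substituent on C5. The acetal on O2/O3 lies outside the reacting centres, blocks loss of nitromethane from what would otherwise be a β-hydroxy nitro unit, and keeps C1 and C4 trans as the chair requires.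

Step 6
Reactants: 8 nitrocyclitol phosphate 2,3-acetonide
Product: 9 nitro tetrol 2,3-acetonide (free hydroxyls on C1, C5, C6 and C7)
Conditions: acid phosphatase, H2O, pH 5.0, 30 °C
Reagents that add atoms: none
Why: Enzymatic hydrolysis of the phosphate monoester at pH 5, where nitronate formation (and with it retro-nitroaldol opening or epimerisation) is suppressed and the acetal is not yet cleaved; no stereocentre is touched.

Step 7
Reactants: 9 nitro tetrol 2,3-acetonide; 10 benzoyl chloride
Product: 11 C7 benzoate (free hydroxyls on C1, C5 and C6)
Conditions: 10 (1.05 equiv), pyridine, −40 to −20 °C
Reagents that add atoms: none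
Why: Kinetically controlled acylation of the single primary hydroxyl with a slight excess of acid chloride at low temperature; the equatorial C1 and C6 hydroxyls react more slowly and the tertiary C5 hydroxyl not at all, and pyridine is too weak a base to ionise the nitro group to a useful extent.

Step 8
Reactants: 11 C7 benzoate
Product: 12 1,6-diacetate 7-benzoate (free tertiary C5 hydroxyl, C4 nitro)
Conditions: Ac2O (3 equiv), pyridine, 0 °C to rt
Reagents that add atoms: acetic anhydride, CC(=O)OC(C)=O
Why: Standard acetylation of the two equatorial secondary hydroxyls; without an acyl-transfer catalyst the axial tertiary C5 hydroxyl stays free, as steps 10 and 11 require, and since neither oxygen β to the nitro group (O3 acetal, O5 free) becomes an ester, elimination to a nitroalkene is not opened up.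

Step 9
Reactants: 12 1,6-diacetate 7-benzoate
Product: 15 C4 ketone (α-hydroxy ketone with free C5 hydroxyl), via DBU nitronate 13 (not isolated), via NH imine 14 (not isolated)
Conditions: DBU (1,8-diazabicyclo[5.4.0]undec-7-ene, 1.05 equiv), THF, −20 °C; then aq. TiCl3 (5 equiv), NH4OAc, THF/H2O, pH 5–6, 0 °C to rt
Reagents that add atoms: water, O
Why: Nef reaction in its reductive (McMurry) form: DBU removes the axial C4 proton to give nitronate 13, TiCl3 (trivalent titanium) reduces both N–O bonds to give the N-unsubstituted imine 14, and water hydrolyses 14 to the ketone. A non-nucleophilic base and a buffered medium are used so that the esters and the strained acetal survive and C3, now α to a carbonyl group, is not enolised; the C4 stereocentre is deliberately erased here.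

Step 10
Reactants: 15 C4 ketone
Product: 16 trans-diaxial C4/C5 diol (C4 hydroxyl on the lower face)
Conditions: NaBH(OAc)3 (3 equiv), MeCN/AcOH 2:1, −20 to 0 °C
Reagents that add atoms: none
Why: Hydroxyl-directed reduction (Saksena–Evans type): the free tertiary C5 hydroxyl displaces acetate on boron and the bound hydride is delivered intramolecularly to the upper face of the C4 carbonyl, so the new hydroxyl is axial, on the lower face and trans to O5. The reagent does not reduce esters or ketones lacking a neighbouring hydroxyl, and the acidic medium prevents enolisation at C3.

Step 11
Reactants: 16 trans-diaxial C4/C5 diol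
Product: 17 oxirane 2,3-acetonide
Conditions: PPh3 (1.5 equiv), diisopropyl azodicarboxylate (1.5 equiv), toluene, 0 to 50 °C
Reagents that add atoms: none
Why: Mitsunobu cyclodehydration of a trans-diaxial 1,2-diol: the secondary C4 hydroxyl becomes an oxyphosphonium leaving group and the anti-periplanar tertiary O5 displaces it (3-exo-tet) with inversion at C4, which places the oxirane on the upper face, cis to the C6 acetate. No base is present, so the acetates do not migrate, and the tertiary hydroxyl is too hindered to be activated itself.

Step 12
Reactants: 17 oxirane 2,3-acetonide
Product: 18 target
Conditions: AcOH/H2O 4:1, 35 °C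
Reagents that add atoms: none
Why: Acid hydrolysis of an isopropylidene acetal: the dioxolane is trans-fused to the cyclohexane, hence strained and cleaved by dilute acetic acid, while an oxirane flanked by acyloxy- and hydroxy-bearing carbons is inductively deactivated towards acid-catalysed opening, as is familiar from anhydro sugars. Base is avoided to the end because the liberated C3 hydroxyl is trans to the oxirane (Payne-type migration) and the C2 hydroxyl is next to the C1 acetate.

## Compound list

Locants C1–C7 and the words up/down in the names of 7–18 follow the target numbering and the view with the oxirane oxygen up.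

1 | (4S,5S)-2,2-dimethyl-1,3-dioxolane-4,5-dimethanol (2,3-O-isopropylidene-L-threitol) | OC[C@@H]1OC(C)(C)O[C@H]1CO | starting material
2 | [(4S,5S)-5-(hydroxymethyl)-2,2-dimethyl-1,3-dioxolan-4-yl]methyl 4-methylbenzenesulfonate | Cc1ccc(cc1)S(=O)(=O)OC[C@@H]1OC(C)(C)O[C@H]1CO | intermediate
3 | [(4S,5R)-5-(iodomethyl)-2,2-dimethyl-1,3-dioxolan-4-yl]methanol | IC[C@@H]1OC(C)(C)O[C@H]1CO | intermediate
4 | [(4S,5S)-2,2-dimethyl-5-(nitromethyl)-1,3-dioxolan-4-yl]methanol | [O-][N+](=O)C[C@@H]1OC(C)(C)O[C@H]1CO | intermediate
5 | (4R,5S)-2,2-dimethyl-5-(nitromethyl)-1,3-dioxolane-4-carbaldehyde, the 2,3-O-isopropylidene form of (2R,3S)-2,3-dihydroxy-4-nitrobutanal | O=C[C@@H]1OC(C)(C)O[C@H]1C[N+](=O)[O-] | intermediate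
6 | dihydroxyacetone phosphate | OCC(=O)COP(O)(O)=O | starting material
7 | open-chain aldol adduct (not isolated): 3,4-dihydroxy-2-oxobutyl dihydrogen phosphate carrying the 5-(nitromethyl)-2,2-dimethyl-1,3-dioxolan-4-yl group on C4; L-threo C3/C4 diol, the 3R,4S sense of the unprotected series | OP(O)(=O)OCC(=O)[C@H](O)[C@@H](O)[C@@H]1OC(C)(C)O[C@H]1C[N+](=O)[O-] | intermediate
8 | nitrocyclitol phosphate 2,3-acetonide: O1 down, O2 up, O3 down, C4 NO2 up, C5 OH up with C7H2OPO3H2 down, O6 up | O[C@H]1[C@@H]2OC(C)(C)O[C@H]2[C@H]([N+](=O)[O-])[C@@](O)(COP(O)(O)=O)[C@@H]1O | intermediate
9 | nitro tetrol 2,3-acetonide: as 8 with C7H2OH | O[C@H]1[C@@H]2OC(C)(C)O[C@H]2[C@H]([N+](=O)[O-])[C@@](O)(CO)[C@@H]1O | intermediate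
10 | benzoyl chloride | O=C(Cl)c1ccccc1 | starting material
11 | C7 benzoate of 9 | O[C@H]1[C@@H]2OC(C)(C)O[C@H]2[C@H]([N+](=O)[O-])[C@@](O)(COC(=O)c3ccccc3)[C@@H]1O | intermediate
12 | 1,6-di-O-acetyl-7-O-benzoyl nitrocyclitol 2,3-acetonide (C5 OH free) | CC(=O)O[C@H]1[C@@H]2OC(C)(C)O[C@H]2[C@H]([N+](=O)[O-])[C@@](O)(COC(=O)c3ccccc3)[C@@H]1OC(C)=O | intermediate
13 | C4 nitronate of 12 as its DBU-H salt (not isolated) | CC(=O)O[C@H]1[C@@H]2OC(C)(C)O[C@H]2C(=[N+]([O-])[O-])[C@@](O)(COC(=O)c3ccccc3)[C@@H]1OC(C)=O.C1CCC2=[NH+]CCCN2CC1 | intermediate
14 | C4 N-unsubstituted imine (not isolated) | CC(=O)O[C@H]1[C@@H]2OC(C)(C)O[C@H]2C(=N)[C@@](O)(COC(=O)c3ccccc3)[C@@H]1OC(C)=O | intermediate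
15 | C4 ketone: 1,6-di-O-acetyl-7-O-benzoyl-5-hydroxy-4-oxo compound, 2,3-acetonide | CC(=O)O[C@H]1[C@@H]2OC(C)(C)O[C@H]2C(=O)[C@@](O)(COC(=O)c3ccccc3)[C@@H]1OC(C)=O | intermediate
16 | trans-diaxial C4/C5 diol: C4 OH down, C5 OH up, 2,3-acetonide | CC(=O)O[C@H]1[C@@H]2OC(C)(C)O[C@H]2[C@@H](O)[C@@](O)(COC(=O)c3ccccc3)[C@@H]1OC(C)=O | intermediate
17 | C4–C5 oxirane (oxygen up) 2,3-acetonide, 1,6-diacetate, 7-benzoate | CC(=O)O[C@H]1[C@@H]2OC(C)(C)O[C@H]2[C@@H]3O[C@]3(COC(=O)c4ccccc4)[C@@H]1OC(C)=O | intermediate
18 | CNP0171674.1: 1,6-di-O-acetyl-7-O-benzoyl C4–C5 oxirane 2,3-diol, (1S,2R,3R,4S,5S,6R) in the numbering used here | CC(=O)O[C@H]1[C@H](O)[C@@H](O)[C@@H]2O[C@]2(COC(=O)c2ccccc2)[C@@H]1OC(C)=O | target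

## Step count and least certain steps

Total step count: 12. Longest linear sequence: 12 steps (1 to 18); 6 and 10 enter as purchased compounds.

**Step 5 (key step).** The most likely failure is slow or incomplete turnover of an α-branched, acetal-bearing aldehyde in the active site. A second is loss of facial selectivity at C1, because the α-carbon of 5 has the D configuration, the series this aldolase handles less strictly. Ring closure could also stall at 7, or give the C5 epimer, because the trans-fused dioxolane raises the strain of the chair. The fallback makes the C6–C1 bond by amine catalysis instead of the enzyme. Setting out from 5, dihydroxyacetone and O-tert-butyl-L-threonine (20 mol %) in N-methylpyrrolidone/water should give, through an enamine and a hydrogen-bonded syn-selective transition state, the phosphate-free open-chain nitro ketose F1 with the same L-threo diol. A catalytic amount of Et3N in methanol then closes the ring by the same reversible nitroaldol addition, and the route is rejoined at 9 (step 6 is then not needed).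

**Step 9 (Nef reaction).** The most likely failure is ring opening by retro-nitroaldol cleavage of C4–C5, or an acetyl shift from O6 to O5, while base acts on a substrate with a free β-hydroxyl. Over-reduction of 14 to the amine and slow hydrolysis at the hindered C4 are further risks. The fallback avoids the nitronate. Setting out from 12, SnCl2·2H2O (divalent tin), PhSH and Et3N in MeCN should reduce the neutral nitro group directly to the C4 oxime F2. F2 is then cleaved with buffered aqueous TiCl3 (reduction of the N–O bond, hydrolysis of 14), and the route is rejoined at 15.

**Step 7 (benzoylation).** The most likely failure is loss of site selectivity leading to over-acylation, because the primary hydroxyl is of the neopentyl type (on the quaternary C5) while the C1 and C6 hydroxyls are unhindered and equatorial. The fallback takes the primary position first with a reagent of larger steric bias. Setting out from 9, tert-butyldimethylsilyl chloride and imidazole in DMF at 0 °C give the C7 silyl ether F3. Acetylation as in step 8 gives the silyl ether diacetate F4, and HF·pyridine in THF frees the primary hydroxyl to give the diacetate alcohol F5. Benzoylation with 10 in pyridine, now with only a tertiary hydroxyl as competitor, rejoins the route at 12.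

**Step 10 (reduction).** The most likely failure is poor facial selectivity if hydride transfer from unbound reagent competes with the delivered one. Undirected attack is expected on the lower face, anti to the axial C5–O bond, and would give the equatorial C4 alcohol, which is cis to O5 and cannot close to the oxirane. Ligand exchange at the hindered tertiary hydroxyl may also be slow. The fallback moves control from the substrate to a catalyst. Setting out from 15, a panel of NADPH-dependent ketoreductases (isopropanol as terminal reductant, aqueous buffer pH 7 with 10 % DMSO) is screened for the member that transfers hydride to the upper face. The route is rejoined at 16, and this fallback makes no new compound (F0).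

**Step 11 (oxirane closure).** The most likely failure is slow formation of the oxyphosphonium ion at the axial C4 hydroxyl, which is flanked by the quaternary C5, so that betaine decomposition and hydrazide adducts take over. The fallback separates activation from closure. Setting out from 16, MeSO2Cl and Et3N in CH2Cl2 at −20 °C (sulfene pathway, which reaches hindered secondary hydroxyls and leaves the tertiary one alone) give the C4 methanesulfonate F6. DBU in MeCN at rt then lets O5 displace the anti-periplanar sulfonate, and the route is rejoined at 17.

## Further compounds

F1 | step 5 | phosphate-free open-chain nitro ketose, 1,3,4-trihydroxy-4-[5-(nitromethyl)-2,2-dimethyl-1,3-dioxolan-4-yl]butan-2-one, L-threo C3/C4 diol | OCC(=O)[C@H](O)[C@@H](O)[C@@H]1OC(C)(C)O[C@H]1C[N+](=O)[O-]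
F2 | step 9 | C4 oxime corresponding to 12 | CC(=O)O[C@H]1[C@@H]2OC(C)(C)O[C@H]2C(=NO)[C@@](O)(COC(=O)c3ccccc3)[C@@H]1OC(C)=O
F3 | step 7 | C7 tert-butyldimethylsilyl ether of 9 | O[C@H]1[C@@H]2OC(C)(C)O[C@H]2[C@H]([N+](=O)[O-])[C@@](O)(CO[Si](C)(C)C(C)(C)C)[C@@H]1O
F4 | step 7 | 1,6-di-O-acetyl derivative of F3 | CC(=O)O[C@H]1[C@@H]2OC(C)(C)O[C@H]2[C@H]([N+](=O)[O-])[C@@](O)(CO[Si](C)(C)C(C)(C)C)[C@@H]1OC(C)=O
F5 | step 7 | 1,6-di-O-acetyl nitrocyclitol 2,3-acetonide with free C7 and C5 hydroxyls | CC(=O)O[C@H]1[C@@H]2OC(C)(C)O[C@H]2[C@H]([N+](=O)[O-])[C@@](O)(CO)[C@@H]1OC(C)=O
F0 | step 10 | none | none
F6 | step 11 | C4 methanesulfonate of 16 | CC(=O)O[C@H]1[C@@H]2OC(C)(C)O[C@H]2[C@@H](OS(C)(=O)=O)[C@@](O)(COC(=O)c3ccccc3)[C@@H]1OC(C)=O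
A1 | alternative 1 | 2,3-di-O-benzyl-1-O-(4-methoxybenzyl)-4-hydroxycyclohexan-6-one (C5 methylene), Ferrier product | COc1ccc(CO[C@H]2[C@H](OCc3ccccc3)[C@@H](OCc3ccccc3)[C@@H](O)CC2=O)cc1
A2 | alternative 1 | methyl 2,3-di-O-benzyl-6-deoxy-4-O-(4-methoxybenzyl)-α-D-xylo-hex-5-enopyranoside | CO[C@H]1OC(=C)[C@@H](OCc2ccc(OC)cc2)[C@H](OCc2ccccc2)[C@H]1OCc1ccccc1
A3 | alternative 2 | cis-fused 2-isopropyl-1,3-dioxolane enone bridging O5 and O6 | C1C(=O)C=C[C@]2(COC(=O)c3ccccc3)O[C@@H](C(C)C)O[C@H]12
A4 | alternative 2 | (1-hydroxy-4-oxocyclohexa-2,5-dien-1-yl)methyl benzoate | O=C1C=CC(O)(COC(=O)c2ccccc2)C=C1
A5 | alternative 2 | isobutyraldehyde | CC(C)C=O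
A6 | alternative 3 | cyclitol cis-5,6-diol, 1-O-(4-methoxybenzyl), 2-O-benzyl, 3,4-O-isopropylidene, 7-O-benzyl | COc1ccc(CO[C@H]2[C@H](OCc3ccccc3)[C@H]4OC(C)(C)O[C@H]4[C@@](O)(COCc3ccccc3)[C@@H]2O)cc1
A7 | alternative 3 | open-chain keto aldehyde precursor of A6 (C6 aldehyde, C5 ketone) | O=C[C@@H](OCc1ccc(OC)cc1)[C@H](OCc1ccccc1)[C@H]1OC(C)(C)O[C@H]1C(=O)COCc1ccccc1
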